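The numbers belong to no real substance; no experiment stands behind them.

In this closed, stirred vessel the starting material leaves by three irreversible routes and also slips into a dormant form that can return; the dormant form counts as reacted, so what we follow is the free starting material.

starting material 0.0020 M; acid 0.00600 mM; protic impurity 1.00 mM; time 6.0 s

    starting material + acid → weak acid + acid + product (k1 = 41000 /M/s)
    starting material ⇌ dormant form (K2 = 0.65, k2 = 0.33 /s)
    starting material → weak acid + product (k3 = 0.14 /s)
    crystals ⇌ weak acid, rate k4*(cs4 - [weak acid]) while solid is left; crystals form when [weak acid] > cs4 (cs4 = 0.036 mM, k4 = 2.6 /s)
    weak acid ⇌ conjugate base + acid, settled at all times (K5 = 3.2 × 10⁻⁹ M)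
    starting material + protic impurity → quenched substrate (k6 = 79 /M/s)

- part of the starting material that has reacted at 6.0 s
- pH of the solution at 6.0 s

- acid is the free proton; pH is minus the decimal logarithm of its molar concentration
- weak acid is meant together with its crystals
- solid, in amounts per volume of the solution: crystals
- what has gone from starting material into another species counts as reacted, even if it can come back
- run time (flask): 6.0 s

The acid step gives its acid back, so we hold the acid at its charge and treat that step as pseudo-first-order at 0.246 /s. Adding the uncatalysed step and the impurity step at its charged 0.0790 /s, the smallest of the three, gives a loss constant of 0.465 /s for free starting material. The bench rule of rapid equilibrium keeps free and dormant forms in balance, so the pool decays at the loss constant over one plus the equilibrium constant, 0.282 /s, and leaves 11.2% free at 6.0 s. But that rule needs exchange much faster than loss, and the exchange constant, forward plus back, is 0.838 /s, so the loss constant is about half of it and we stand at the border of the rule.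

We therefore integrate the pair exactly. Free starting material is a sum of two decays whose constants add up to loss plus exchange and multiply to loss times the back constant 0.508 /s. The one that matters is the slow constant, the smaller of these two rates, 0.218 /s, beside a fast one of 1.09 /s. The slow term carries 33.4% of the charge, and with the fast term our reckoning leaves 9.16% free, which is 90.8% reacted.

The forecast gives 90.5% and pH 5.219, on the ground that “Acid is only consumed by a tiny dissociation of the weak acid”.

The flask gives 90.5% reacted and pH 5.22 at 6.0 s, so 9.5% stands free, a little more than our 9.16%, with the protic impurity at 76% of its charge where we held it whole. In a second flask, like this one but with 1.5 × 10⁻⁵ M of acid, the loss constant becomes 0.834 /s and the slow constant 0.311 /s, and the slow term leaves 2.89%. That flask holds 3.0% of its starting material at 6.00 s.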